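Compound numbers refer to the steps and the compound list below. The tetrahydrofuran ring is numbered O1, C2, C3, C4, C5, where C2 is the carbon that comes from the aldehyde in the ring closure and C5 is the former carbinol carbon. All ring descriptors use this numbering.

## Analysis of the target

The target 15 is a 2,5-diaryl-3,4-bis(hydroxymethyl)tetrahydrofuran: one five-membered ring (O1, C2 to C5) with a 4-hydroxy-3,5-dimethoxyphenyl group on C2 and on C5 and a CH2OH group on C3 and on C4. All four ring carbons are stereocentres, (2S,3S,4S,5R) in this numbering. The two aryl groups are cis to each other, the two hydroxymethyl groups are trans, C4/C5 is trans and C2/C3 is cis. The two halves have the same constitution, but the single cis relation at C2/C3 removes every symmetry element, so a symmetric dimerisation cannot give the compound without a later differentiating event. This arrangement is also the less stable one: the all-trans ring is the thermodynamic sink, and O1–C2 and O1–C5 are benzylic ether bonds next to electron-rich arenes that acid can ionise and so epimerise. The free phenols are easily oxidised to quinone methides and the ring C–O bonds can be hydrogenolysed, which restricts the end game. The strategy rests on C2, which carries an aryl group, O1 and C3. That is the pattern an aryl aldehyde carbon acquires when a C5 hydroxyl adds to it and the γ-carbon of an allylsilane on C4 captures the resulting oxocarbenium ion, leaving on C3 a vinyl group as a latent hydroxymethyl group.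

## Retrosynthetic reasoning

**15 to 14.** The last disconnection removes three O-benzyl bonds: both phenols and the C4 hydroxymethyl oxygen of 15 are carried as benzyl ethers in 14. The phenols must be masked against the Lewis acid, the metathesis catalyst and the oxidant of the later steps, and one kind of protecting group allows one final operation. The forward step has to cleave O-benzyl bonds without opening the ring at its own benzylic C–O bonds.

**14 to 11.** The C3 hydroxymethyl group is traced back to the C3 vinyl group of 11. A vinyl group is what an allylsilane leaves behind after it has acted as a nucleophile, and it keeps the C3 and C4 side chains differentiated without a further protecting group. The forward step must cleave the alkene and reduce the resulting carbonyl group without epimerising C3 and without attacking the arenes.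

**11 to 9 and 2.** The ring is opened at O1–C2 and C2–C3. This cut is chosen because C2 is the one ring carbon that can be an aldehyde carbon, and because it creates the two difficult centres, C2 and C3, in the ring-forming event itself. It divides the molecule into the allylsilane alcohol 9 and the aldehyde 2. The forward reaction has to generate an oxocarbenium ion from the C5 hydroxyl and 2, close the ring through the γ-carbon of the allylsilane, and do so 2,5-cis and 3,4-trans under kinetic control.

**9 to 7 and 8.** The internal alkene of 9 is cut by a cross-metathesis transform to the terminal alkene 7 and allyltrimethylsilane 8. The acid-sensitive allylsilane is thus introduced one step before it is used, and 7 is the direct product of an allylation.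

**7 to 2 and 5.** The bond between the carbinol carbon and the allylic carbon (C5–C4 of the later ring) is cut to aldehyde 2 and the (E)-γ-substituted allylboronate 5. One step then sets both centres: the anti relation follows from the (E) geometry of 5 in a chair transition state, and the absolute configuration from a chiral Brønsted acid catalyst. Aldehyde 2 is used twice in the synthesis, which is how the constitutional symmetry of 15 is exploited.

**5 to 4 to 3, and 2 to 1.** The C–B bond of 5 is traced to the allylic C–Cl bond of 4, and the benzyl ether of 4 to one of the two equivalent chlorides of 3, which already has the (E) geometry. Aldehyde 2 is the O-benzyl ether of syringaldehyde 1.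

## Alternatives that were turned down

**Alternative 1:** This route disconnects the two arenes and leaves the tetrahydrofuran intact. Each syringyl ring is cut at two C–C bonds to a masked malonaldehyde on the ring carbon and a symmetrical ketone.
- Forward key step: the bis-vinamidinium core A2 condenses at both ends with the ketone 1,3-dimethoxyacetone A3 under strong base. Each molecule of A3 closes one phenol ring, giving A1, which is 15 with both hydroxymethyl groups as benzyl ethers.
- For: the phenols appear unprotected and late, and no electron-rich arene is present while the heterocycle is built, so benzylic ionisation and arene oxidation are not an issue. On these two points it is stronger than the chosen route.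
- Against: all four stereocentres must already exist in A2, so the key step does not address the real problem, the 2,3-cis relation on a 2,5-cis ring. In A2, C2 and C5 are acidic (α to an iminium/enamine system) and O1 is β to it, so the basic condensation invites epimerisation to the trans series and E1cB opening of the ring. Four C–C bonds and two rings are made to build an arene that 1 supplies ready-made, so step economy is poor.
- In its place the chosen route takes both aryl groups from 1 and spends its key step on the two difficult stereocentres.

**Alternative 2:** This route disconnects O1–C2 and O1–C5 and reconnects C2 to C5, which leads to the cyclobutane A5, a head-to-head photodimer of methyl sinapate A6 with trans ester groups.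
- Forward key step: a two-electron oxidant converts the bis-phenol A5 into a bis-quinone methide by breaking the bond between the two benzylic carbons. The aqueous solvent then supplies the bridging oxygen at both carbons, closing the ring to the diester A4, and ester reduction would give 15.
- For: it is by far the shortest route (three or four steps from A6), needs no protecting groups, and carries the 3,4-trans relation over from the cyclobutane. On step count it is clearly stronger than the chosen route.
- Against: C2 and C5 pass through planar quinone methide carbons and are set by two hydration events with no controlling element. A mixture of 2,5-cis and 2,5-trans rings is expected with the all-trans isomer favoured, whereas 15 needs one benzylic centre cis and the other trans to its neighbouring side chain. There is no source of absolute configuration, since A5 forms as a racemate and is not the usual photodimer. A syringyl quinone methide can also be captured by the neighbouring arene, which leads to aryltetralins.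
- The chosen route is about twice as long but offers an assignable control element for every centre and catalytic enantiocontrol.

**Alternative 3:** This route disconnects C3–C4 and O1–C5, leading to the aryl β-keto ester A8 and the nitroalkene A9, which has the nitro group on the benzylic carbon.
- Forward key step: a bifunctional squaramide catalyses the Michael addition of A8 to A9 (C3–C4), and the enol oxygen then displaces the nitro group at the benzylic carbon (O1–C5) to give the 4,5-trans dihydrofuran A7.
- For: one catalytic asymmetric operation closes the ring and sets C4 and C5, the route is as convergent as the chosen one, and the C3 carbon is already at the ester level. Its ring-forming step belongs to a class with well-understood enantiocontrol, and on that point it is stronger.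
- Against: A7 still has the C2=C3 double bond, so half of the stereochemical problem remains and must be solved on a tetrasubstituted, push-pull alkene that is hard to reduce. Cis addition of hydrogen would give the required 2,3-cis relation, but 15 needs delivery to the face that carries the C4 side chain. Attack on the open face gives the 2,3-cis-3,4-cis ring, and epimerisation of the C3 ester from there leads to the all-trans series. Aromatisation of A7 to a furan and hydrogenolysis of the C5–O bond are further risks.
- The chosen route creates C2 and C3 as sp3 centres in the ring closure and is shorter after the key step.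

Key step: step 6

## Assumptions

- (R)-TRIP is assumed to direct the allyl group to the same aldehyde face as with other aryl aldehydes, giving the (1R) carbinol; if the sense proves opposite, the antipodal acid is used.
- Compound 9 is drawn as the (E)-isomer; a minor (Z)-isomer from the metathesis is carried along, because the alkene geometry is not kept in the product of step 6.

## Route

**Step 1**
Reactants: 1 syringaldehyde
Product: 2 4-(benzyloxy)-3,5-dimethoxybenzaldehyde
Conditions: BnBr, K2CO3, DMF, 60 °C
Reagents that add atoms: benzyl bromide, BrCc1ccccc1
Why: Williamson etherification of an acidic phenol (phenoxide para to the formyl group) with a reactive benzylic halide; the aldehyde is untouched.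

**Step 2**
Reactants: 3 (E)-1,4-dichlorobut-2-ene (threefold excess)
Product: 4 (E)-1-(benzyloxy)-4-chlorobut-2-ene
Conditions: BnOH, NaH, THF, 0 °C to rt
Reagents that add atoms: benzyl alcohol, OCc1ccccc1
Why: Williamson SN2 substitution of one allylic chloride by sodium benzyloxide; the excess of the symmetrical dichloride suppresses the bis-ether, and the (E) geometry is retained.

**Step 3**
Reactants: 4 (E)-1-(benzyloxy)-4-chlorobut-2-ene
Product: 5 (E)-2-[4-(benzyloxy)but-2-en-1-yl]-4,4,5,5-tetramethyl-1,3,2-dioxaborolane
Conditions: B2pin2, Pd2(dba)3 (tris(dibenzylideneacetone)dipalladium, 1 mol %), THF, 60 °C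
Reagents that add atoms: bis(pinacolato)diboron, CC1(C)OB(OC1(C)C)B1OC(C)(C)C(C)(C)O1
Why: Miyaura-type borylation of an allylic chloride: oxidative addition to zerovalent palladium gives a syn π-allyl complex, and transmetalation with the diboron reagent and reductive elimination at the less substituted terminus give the linear (E)-allylboronate. The benzyl ether is a poor leaving group and is not ionised.

**Step 4**
Reactants: 2 4-(benzyloxy)-3,5-dimethoxybenzaldehyde, 5 (E)-2-[4-(benzyloxy)but-2-en-1-yl]-4,4,5,5-tetramethyl-1,3,2-dioxaborolane
Product: 7 (1R,2S)-1-(4-benzyloxy-3,5-dimethoxyphenyl)-2-(benzyloxymethyl)but-3-en-1-ol, via pinacol borate ester 6 (not isolated)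
Conditions: (R)-TRIP ((R)-3,3'-bis(2,4,6-triisopropylphenyl)-1,1'-binaphthyl-2,2'-diyl hydrogen phosphate, 5 mol %), toluene, −30 °C; aq. NaHCO3
Reagents that add atoms: none
Why: Chiral phosphoric acid-catalysed allylboration through a closed chair (Zimmerman–Traxler) transition state: the (E)-γ-substituent is equatorial and gives the anti relation (C4/C5 of the later ring). The acid, hydrogen-bonded to a boronate oxygen and to the formyl hydrogen, selects the aldehyde face and sets the carbinol centre as (1R); work-up hydrolyses the borate ester 6.

**Step 5**
Reactants: 7 (1R,2S)-1-(4-benzyloxy-3,5-dimethoxyphenyl)-2-(benzyloxymethyl)but-3-en-1-ol, 8 allyltrimethylsilane (5 equiv)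
Product: 9 (1R,2S,3E)-1-(4-benzyloxy-3,5-dimethoxyphenyl)-2-(benzyloxymethyl)-5-(trimethylsilyl)pent-3-en-1-ol
Conditions: second-generation Grubbs catalyst RuCl2(H2IMes)(PCy3)(=CHPh) (5 mol %), CH2Cl2, 40 °C
Reagents that add atoms: none
Why: Olefin cross-metathesis of a branched monosubstituted alkene with an excess of a readily dimerising partner; the free alcohol, the benzyl ethers and the arene are inert to the catalyst, and the (E)-alkene should predominate. No stereocentre is touched.

**Step 6**
Reactants: 9 (1R,2S,3E)-1-(4-benzyloxy-3,5-dimethoxyphenyl)-2-(benzyloxymethyl)-5-(trimethylsilyl)pent-3-en-1-ol, 2 4-(benzyloxy)-3,5-dimethoxybenzaldehyde (1.2 equiv)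
Product: 11 (2S,3R,4S,5R)-2,5-bis(4-benzyloxy-3,5-dimethoxyphenyl)-4-(benzyloxymethyl)-3-vinyltetrahydrofuran, via oxocarbenium ion 10 (not isolated)
Conditions: BF3·OEt2 (1.5 equiv), CH2Cl2, −78 °C; Et3N, then aq. NaHCO3 at −78 °C
Reagents that add atoms: none
Why: BF3·OEt2 activates 2, the hydroxyl of 9 adds, and the hemiacetal ionises to the aryl-stabilised (E)-oxocarbenium ion 10 (O1–C2). The γ-carbon of the allylsilane (the alkene carbon on C4) attacks C2 anti to silicon and the β-silyl cation loses Me3Si to fluoride, leaving the C3 vinyl group (C2–C3); the closest known reaction type is the intramolecular Sakurai (silyl-Prins) condensation of 5-silylpent-3-en-1-ols with aldehydes to 3-vinyltetrahydrofurans. The one ring closes in a five-membered mode that is exo with respect to the alkene, with the O1=C2 bond inside the ring, and the β-silicon effect directs attack to the γ-carbon and away from a 2-oxonia-Cope or six-ring Prins path. C2 is controlled by the (E) geometry of 10 together with the pseudo-equatorial placing of the C5 aryl group, which leaves the C5 hydrogen and not the aryl group on the ring face of the C2 hydrogen and so brings the two aryl groups cis. C3 is controlled by the C4 centre: with C4–H in the alkene plane (inside) and CH2OBn outside, the alkene face that can reach C2 puts the vinyl group trans to CH2OBn, and the two preferences together amount to 2,3-cis. C4 and C5 are not touched, because the C5–O bond is kept and becomes part of the ring. The step needs kinetic control, that is, closure faster than ionisation of the benzylic C–O bonds of 9 and 11; the low temperature, the cold basic quench and the weak cation stabilisation by a para oxygen twisted out of plane between two methoxy groups should secure it. A (Z)-isomer in 9 should give the same product, since the alkene geometry is lost in the vinyl group and the inside position of C4–H is preferred even more strongly there.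

**Step 7**
Reactants: 11 (2S,3R,4S,5R)-2,5-bis(4-benzyloxy-3,5-dimethoxyphenyl)-4-(benzyloxymethyl)-3-vinyltetrahydrofuran
Product: 14 [(2S,3S,4S,5R)-2,5-bis(4-benzyloxy-3,5-dimethoxyphenyl)-4-(benzyloxymethyl)tetrahydrofuran-3-yl]methanol, via ozonide 12 (not isolated), via aldehyde 13 (not isolated)
Conditions: O3, CH2Cl2, −78 °C (Sudan Red 7B end point); then NaBH4, MeOH, −78 to 0 °C
Reagents that add atoms: ozone, [O-][O+]=O
Why: Ozonolysis of the only alkene to the secondary ozonide 12 and hydride reduction in the same flask through aldehyde 13 to the primary alcohol. The terminal alkene reacts with ozone far faster than the trialkoxyarenes or the benzyl ethers when the dye marks the end point, and immediate reduction at low temperature leaves the enolisable C3 centre no time to epimerise (the change of the C3 descriptor from R to S is a priority change only).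

**Step 8**
Reactants: 14 [(2S,3S,4S,5R)-2,5-bis(4-benzyloxy-3,5-dimethoxyphenyl)-4-(benzyloxymethyl)tetrahydrofuran-3-yl]methanol
Product: 15 [(2S,3S,4S,5R)-2,5-bis(4-hydroxy-3,5-dimethoxyphenyl)tetrahydrofuran-3,4-diyl]dimethanol
Conditions: H2 (1 atm), Pd/C (10 %), EtOAc/MeOH, rt
Reagents that add atoms: none
Why: Hydrogenolysis of the three benzyl ethers over Pd/C in neutral solvent; the ring C–O bonds, secondary ethers flanked by substituents and not activated by acid, should be cleaved more slowly than the O-benzyl groups, and no stereocentre is affected.

## Compound list

1 | syringaldehyde (4-hydroxy-3,5-dimethoxybenzaldehyde) | COc1cc(C=O)cc(OC)c1O | starting material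
2 | 4-(benzyloxy)-3,5-dimethoxybenzaldehyde | COc1cc(C=O)cc(OC)c1OCc1ccccc1 | intermediate
3 | (E)-1,4-dichlorobut-2-ene | ClC/C=C/CCl | starting material
4 | (E)-1-(benzyloxy)-4-chlorobut-2-ene | ClC/C=C/COCc1ccccc1 | intermediate
5 | (E)-2-[4-(benzyloxy)but-2-en-1-yl]-4,4,5,5-tetramethyl-1,3,2-dioxaborolane | CC1(C)OB(C/C=C/COCc2ccccc2)OC1(C)C | intermediate
6 | 2-{[(1R,2S)-1-(4-benzyloxy-3,5-dimethoxyphenyl)-2-(benzyloxymethyl)but-3-en-1-yl]oxy}-4,4,5,5-tetramethyl-1,3,2-dioxaborolane (pinacol borate ester of 7, not isolated) | CC1(C)OB(O[C@@H](c2cc(OC)c(OCc3ccccc3)c(OC)c2)[C@H](COCc2ccccc2)C=C)OC1(C)C | intermediate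
7 | (1R,2S)-1-(4-benzyloxy-3,5-dimethoxyphenyl)-2-(benzyloxymethyl)but-3-en-1-ol (anti) | O[C@@H](c1cc(OC)c(OCc2ccccc2)c(OC)c1)[C@H](COCc1ccccc1)C=C | intermediate
8 | allyltrimethylsilane | C=CC[Si](C)(C)C | starting material
9 | (1R,2S,3E)-1-(4-benzyloxy-3,5-dimethoxyphenyl)-2-(benzyloxymethyl)-5-(trimethylsilyl)pent-3-en-1-ol | O[C@@H](c1cc(OC)c(OCc2ccccc2)c(OC)c1)[C@H](COCc1ccccc1)/C=C/C[Si](C)(C)C | intermediate
10 | (E)-[(4-benzyloxy-3,5-dimethoxyphenyl)methylidene][(1R,2S,3E)-1-(4-benzyloxy-3,5-dimethoxyphenyl)-2-(benzyloxymethyl)-5-(trimethylsilyl)pent-3-en-1-yl]oxonium (oxocarbenium ion, not isolated) | COc1cc(/C=[O+]/[C@@H](c2cc(OC)c(OCc3ccccc3)c(OC)c2)[C@H](COCc2ccccc2)/C=C/C[Si](C)(C)C)cc(OC)c1OCc1ccccc1 | intermediate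
11 | (2S,3R,4S,5R)-2,5-bis(4-benzyloxy-3,5-dimethoxyphenyl)-4-(benzyloxymethyl)-3-vinyltetrahydrofuran | COc1cc([C@H]2O[C@@H](c3cc(OC)c(OCc4ccccc4)c(OC)c3)[C@H](COCc3ccccc3)[C@H]2C=C)cc(OC)c1OCc1ccccc1 | intermediate
12 | 3-[(2S,3R,4S,5R)-2,5-bis(4-benzyloxy-3,5-dimethoxyphenyl)-4-(benzyloxymethyl)tetrahydrofuran-3-yl]-1,2,4-trioxolane (secondary ozonide, both epimers at the trioxolane carbon, not isolated) | COc1cc([C@H]2O[C@@H](c3cc(OC)c(OCc4ccccc4)c(OC)c3)[C@H](COCc3ccccc3)[C@H]2C2OCOO2)cc(OC)c1OCc1ccccc1 | intermediate
13 | (2S,3R,4S,5R)-2,5-bis(4-benzyloxy-3,5-dimethoxyphenyl)-4-(benzyloxymethyl)tetrahydrofuran-3-carbaldehyde (not isolated) | COc1cc([C@H]2O[C@@H](c3cc(OC)c(OCc4ccccc4)c(OC)c3)[C@H](COCc3ccccc3)[C@H]2C=O)cc(OC)c1OCc1ccccc1 | intermediate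
14 | [(2S,3S,4S,5R)-2,5-bis(4-benzyloxy-3,5-dimethoxyphenyl)-4-(benzyloxymethyl)tetrahydrofuran-3-yl]methanol | COc1cc([C@H]2O[C@@H](c3cc(OC)c(OCc4ccccc4)c(OC)c3)[C@H](COCc3ccccc3)[C@H]2CO)cc(OC)c1OCc1ccccc1 | intermediate
15 | [(2S,3S,4S,5R)-2,5-bis(4-hydroxy-3,5-dimethoxyphenyl)tetrahydrofuran-3,4-diyl]dimethanol | COc1cc([C@H]2O[C@@H](c3cc(OC)c(O)c(OC)c3)[C@H](CO)[C@H]2CO)cc(OC)c1O | target

## Step count and least certain steps

Total step count: 8. Longest linear sequence: 7 steps (3 to 4 to 5 to 7 to 9 to 11 to 14 to 15; steps 2 to 8).

**Step 6 (key step).** What may go wrong: poor facial selectivity at C2 or C3, that is, closure through the 2,5-trans arrangement (C5 aryl pseudo-axial, giving the all-trans ring) or through the 3,4-cis rotamer (CH2OBn inside). The required transition state places the silylmethyl-bearing alkene carbon next to the C2 aryl group, and its penalty relative to these two alternatives cannot be predicted with confidence. Acid-mediated equilibration of the benzylic centres of 11 toward the all-trans ring, and ionisation or protodesilylation of 9 before it condenses, are further risks.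

**Step 4.** What may go wrong: insufficient enantioselectivity or an unexpected sense of induction, because the γ-benzyloxymethyl group of 5 is larger and more Lewis basic than the alkyl groups usually carried through this catalysis. Erosion of the anti selectivity through a slow background reaction is also possible.

Fallback (sets out from 4, returns at 7): HSiCl3 with CuCl (catalytic) and iPr2NEt in Et2O converts 4 into the allylsilane (E)-[4-(benzyloxy)but-2-en-1-yl]trichlorosilane F1. Under chiral bisphosphoramide Lewis-base catalysis (CH2Cl2, −78 °C), F1 adds to 2 through a closed chair transition state at hypervalent silicon, in which the (E) geometry again gives the anti product. Aqueous NaHCO3 work-up gives 7.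

**Step 7.** What may go wrong: over-oxidation of the two electron-rich arenes or of the benzylic ether positions by ozone if the end point is missed, and epimerisation at C3 (or β-elimination of O1) through aldehyde 13 if the reduction lags.

Fallback (sets out from 11, returns at 13 and then 14): dihydroxylation with K2OsO4·2H2O (catalytic) and N-methylmorpholine N-oxide in acetone/water gives the diol 1-[(2S,4S,5R)-2,5-bis(4-benzyloxy-3,5-dimethoxyphenyl)-4-(benzyloxymethyl)tetrahydrofuran-3-yl]ethane-1,2-diol F2 as both carbinol epimers, with the ring configuration of 11. NaIO4 in THF/water cleaves F2 to aldehyde 13, which is reduced at once with NaBH4 in MeOH at 0 °C to 14.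

**Step 8.** What may go wrong: hydrogenolysis of the ring benzylic C–O bonds (O1–C2, O1–C5) once the phenols are free, since the aliphatic benzyl ether needs longer contact with the catalyst than the two aryl benzyl ethers. Incomplete cleavage of that aliphatic ether is the opposite failure.

Fallback (sets out from 14, returns at 15): non-reductive debenzylation of 14 with BCl3 and pentamethylbenzene as cation scavenger in CH2Cl2 at −78 °C, quenched cold with MeOH, gives 15 directly. This cleaves aryl and alkyl benzyl ethers without hydrogen and makes no new isolated compound.

## Further compounds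

F1 | step 4 | (E)-[4-(benzyloxy)but-2-en-1-yl]trichlorosilane | Cl[Si](Cl)(Cl)C/C=C/COCc1ccccc1
F2 | step 7 | 1-[(2S,4S,5R)-2,5-bis(4-benzyloxy-3,5-dimethoxyphenyl)-4-(benzyloxymethyl)tetrahydrofuran-3-yl]ethane-1,2-diol (both carbinol epimers, ring configuration as in 11) | COc1cc([C@H]2O[C@@H](c3cc(OC)c(OCc4ccccc4)c(OC)c3)[C@H](COCc3ccccc3)[C@H]2C(O)CO)cc(OC)c1OCc1ccccc1
F0 | step 8 | none | none
A1 | alternative 1 | (2S,3S,4S,5R)-3,4-bis(benzyloxymethyl)-2,5-bis(4-hydroxy-3,5-dimethoxyphenyl)tetrahydrofuran | COc1cc([C@H]2O[C@@H](c3cc(OC)c(O)c(OC)c3)[C@H](COCc3ccccc3)[C@H]2COCc2ccccc2)cc(OC)c1O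
A2 | alternative 1 | 3,4-bis(benzyloxymethyl)tetrahydrofuran-2,5-diyl bis(vinamidinium) bis(hexafluorophosphate), ring configuration as in 15 | C[N+](C)=CC(=CN(C)C)[C@H]1O[C@@H](C(C=[N+](C)C)=CN(C)C)[C@H](COCc2ccccc2)[C@H]1COCc1ccccc1.F[P-](F)(F)(F)(F)F.F[P-](F)(F)(F)(F)F
A3 | alternative 1 | 1,3-dimethoxyacetone | COCC(=O)COC
A4 | alternative 2 | dimethyl (2S,3R,4R,5R)-2,5-bis(4-hydroxy-3,5-dimethoxyphenyl)tetrahydrofuran-3,4-dicarboxylate (ring numbering as for 15) | COc1cc([C@H]2O[C@@H](c3cc(OC)c(O)c(OC)c3)[C@H](C(=O)OC)[C@H]2C(=O)OC)cc(OC)c1O
A5 | alternative 2 | dimethyl all-trans-3,4-bis(4-hydroxy-3,5-dimethoxyphenyl)cyclobutane-1,2-dicarboxylate (head-to-head photodimer, one enantiomer drawn) | COc1cc([C@@H]2[C@@H](c3cc(OC)c(O)c(OC)c3)[C@H](C(=O)OC)[C@H]2C(=O)OC)cc(OC)c1O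
A6 | alternative 2 | methyl (E)-sinapate | COC(=O)/C=C/c1cc(OC)c(O)c(OC)c1
A7 | alternative 3 | methyl 4,5-trans-2,5-bis(4-benzyloxy-3,5-dimethoxyphenyl)-4-[(tert-butyldimethylsilyloxy)methyl]-4,5-dihydrofuran-3-carboxylate | COc1cc(C2=C(C(=O)OC)[C@@H](CO[Si](C)(C)C(C)(C)C)[C@H](c3cc(OC)c(OCc4ccccc4)c(OC)c3)O2)cc(OC)c1OCc1ccccc1
A8 | alternative 3 | methyl 3-(4-benzyloxy-3,5-dimethoxyphenyl)-3-oxopropanoate | COC(=O)CC(=O)c1cc(OC)c(OCc2ccccc2)c(OC)c1
A9 | alternative 3 | (E)-tert-butyl{[3-(4-benzyloxy-3,5-dimethoxyphenyl)-3-nitroprop-2-en-1-yl]oxy}dimethylsilane | [O-][N+](=O)/C(=C/CO[Si](C)(C)C(C)(C)C)c1cc(OC)c(OCc2ccccc2)c(OC)c1
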